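**Retrosynthetic overview**

1. Numbering: O1, C2 (3,4-dimethoxyphenyl), C3 (CH3), C4 (CH3), C5 (3,4,5-trimethoxyphenyl). The strategy rests on C5, which is benzylic and bonded to O1: in an open-chain 3,4,5-trimethoxybenzyl ether its C–H bonds are doubly activated toward a carbene placed at C4.
2. The C4 methyl is traced back to the C4 methyl ester 14 (reduction, tosylation, hydride displacement). 14 is traced back to its C4 epimer 13 by methoxide equilibration, since the ester makes C4 epimerisable.
3. The only ring, the oxolane, is opened at C4–C5: dirhodium-carbene 1,5 C–H insertion of α-diazo ester 12 gives 13 (ring formed in step 8).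
4. 12 comes from ester 10 by benzoylation and debenzoylative diazo transfer; 10 from alkene 6 (hydroboration, oxidation, esterification); 6 from alcohol 4 and benzyl bromide 5.
5. 4 comes from 3,4-dimethoxybenzaldehyde 1 and (E)-crotylboronate 2 by asymmetric crotylboration, which sets C2 and C3 (anti).

Key step: step 8

Remark on the chemistry (assumption): the phosphoric acid of step 1 is taken to direct crotyl transfer as (R)-acid to the Re face and (S)-acid to the Si face of an aryl aldehyde, so the (S)-acid is specified. The configuration of 4 would be checked (MTPA esters) before it is carried on, and the enantiomeric acid used if the check showed the opposite sense.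

**Step 1**
Reactants: 1 3,4-dimethoxybenzaldehyde; 2 (E)-crotylboronic acid pinacol ester
Product: 4 (1S,2S)-1-(3,4-dimethoxyphenyl)-2-methylbut-3-en-1-ol (anti), via O-pinacolboryl ether 3 (not isolated)
Conditions: (S)-3,3′-bis(2,4,6-triisopropylphenyl)-1,1′-binaphthyl-2,2′-diyl hydrogen phosphate [(S)-TRIP, 5 mol %], PhMe, −30 °C; aq. NaHCO3 work-up
Reagents that add atoms: none
Why: Chiral phosphoric acid-catalysed crotylboration through a closed chair (Zimmerman–Traxler) transition state, in which the (E)-crotyl geometry gives the anti relationship and the (S)-acid is expected to direct addition to the Si face of the aldehyde, setting the carbinol carbon (S, future C2) and the methyl-bearing carbon (S, future C3).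

**Step 2**
Reactants: 4 (1S,2S)-1-(3,4-dimethoxyphenyl)-2-methylbut-3-en-1-ol; 5 5-(bromomethyl)-1,2,3-trimethoxybenzene (3,4,5-trimethoxybenzyl bromide)
Product: 6 5-({[(1S,2S)-1-(3,4-dimethoxyphenyl)-2-methylbut-3-en-1-yl]oxy}methyl)-1,2,3-trimethoxybenzene
Conditions: NaH, THF/DMF 4:1, 0 °C; then 5, Bu4NI (cat.), 0 °C → rt
Reagents that add atoms: none
Why: Williamson ether synthesis, the sodium alkoxide of 4 displacing bromide from the primary benzylic bromide without breaking a bond to either stereocentre and without the acid that would ionise the electron-rich benzylic carbinol.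

**Step 3**
Reactants: 6 5-({[(1S,2S)-1-(3,4-dimethoxyphenyl)-2-methylbut-3-en-1-yl]oxy}methyl)-1,2,3-trimethoxybenzene
Product: 8 (3S,4S)-4-(3,4-dimethoxyphenyl)-3-methyl-4-[(3,4,5-trimethoxyphenyl)methoxy]butan-1-ol, via B-alkyl-9-BBN adduct 7 (not isolated)
Conditions: 9-borabicyclo[3.3.1]nonane (9-BBN), THF, 0 °C → rt; then NaOH, H2O2, H2O, 0 °C → rt
Reagents that add atoms: hydrogen peroxide, OO (the hydroxyl oxygen of 8); 9-BBN, B1C2CCCC1CCC2 (boron and its bicycle are present in 7 only)
Why: Anti-Markovnikov hydroboration–oxidation, the bulky dialkylborane placing boron on the terminal carbon of the monosubstituted alkene and alkaline peroxide replacing it by hydroxyl, with no new stereocentre formed and the ethers untouched.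

**Step 4**
Reactants: 8 (3S,4S)-4-(3,4-dimethoxyphenyl)-3-methyl-4-[(3,4,5-trimethoxyphenyl)methoxy]butan-1-ol
Product: 9 (3S,4S)-4-(3,4-dimethoxyphenyl)-3-methyl-4-[(3,4,5-trimethoxyphenyl)methoxy]butanoic acid
Conditions: 2,2,6,6-tetramethylpiperidin-1-oxyl (TEMPO, 0.2 equiv), PhI(OAc)2 (2.2 equiv), MeCN/H2O 1:1, rt
Reagents that add atoms: water, O
Why: Nitroxyl (oxoammonium)-catalysed oxidation with PhI(OAc)2 as terminal oxidant, which takes the primary alcohol through the aldehyde hydrate to the acid under near-neutral conditions that spare the benzylic ethers and the electron-rich arenes.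

**Step 5**
Reactants: 9 (3S,4S)-4-(3,4-dimethoxyphenyl)-3-methyl-4-[(3,4,5-trimethoxyphenyl)methoxy]butanoic acid
Product: 10 methyl (3S,4S)-4-(3,4-dimethoxyphenyl)-3-methyl-4-[(3,4,5-trimethoxyphenyl)methoxy]butanoate
Conditions: Me3SiCHN2, PhMe/MeOH 4:1, 0 °C → rt
Reagents that add atoms: trimethylsilyldiazomethane, C[Si](C)(C)C=[N+]=[N-]
Why: Esterification by O-methylation of the carboxylic acid with trimethylsilyldiazomethane in methanol, a neutral method that keeps acid away from the benzylic ether.

**Step 6**
Reactants: 10 methyl (3S,4S)-4-(3,4-dimethoxyphenyl)-3-methyl-4-[(3,4,5-trimethoxyphenyl)methoxy]butanoate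
Product: 11 methyl (3S,4S)-2-benzoyl-4-(3,4-dimethoxyphenyl)-3-methyl-4-[(3,4,5-trimethoxyphenyl)methoxy]butanoate (both C2 epimers, keto/enol)
Conditions: NaH, PhCO2Me, MeOH (cat.), DME, 85 °C; then AcOH, 0 °C
Reagents that add atoms: methyl benzoate, COC(=O)c1ccccc1
Why: Crossed Claisen condensation, the sodium ester enolate being C-benzoylated by non-enolisable methyl benzoate and the equilibrium pulled through by deprotonation of the β-keto ester, while the new C2 centre is of no consequence and the C3 and C4 hydrogens are not acidic.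

**Step 7**
Reactants: 11 methyl (3S,4S)-2-benzoyl-4-(3,4-dimethoxyphenyl)-3-methyl-4-[(3,4,5-trimethoxyphenyl)methoxy]butanoate
Product: 12 methyl (3S,4S)-2-diazo-4-(3,4-dimethoxyphenyl)-3-methyl-4-[(3,4,5-trimethoxyphenyl)methoxy]butanoate
Conditions: 4-nitrobenzenesulfonyl azide, DBU, CH2Cl2, 0 °C → rt
Reagents that add atoms: 4-nitrobenzenesulfonyl azide, [N-]=[N+]=NS(=O)(=O)c1ccc(cc1)[N+](=O)[O-]
Why: Deacylative (Regitz-type) diazo transfer, the β-keto ester enolate attacking the electron-poor sulfonyl azide and the triazene intermediate fragmenting with transfer of the benzoyl group to the sulfonamide nitrogen to leave the α-diazo ester.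

**Step 8**
Reactants: 12 methyl (3S,4S)-2-diazo-4-(3,4-dimethoxyphenyl)-3-methyl-4-[(3,4,5-trimethoxyphenyl)methoxy]butanoate
Product: 13 methyl (2R,3S,4S,5S)-5-(3,4-dimethoxyphenyl)-4-methyl-2-(3,4,5-trimethoxyphenyl)oxolane-3-carboxylate (ester at C4 of the target numbering; cis to the C5 aryl group; trans to the C3 methyl)
Conditions: Rh2(O2CCPh3)4 (1 mol %), CH2Cl2, slow addition of 12, −78 °C → rt
Reagents that add atoms: none
Why: Rh2(O2CCPh3)4 expels N2 from 12 to give an electrophilic rhodium carbene at C4, which inserts into one benzylic C–H bond of the OCH2Ar group through a concerted, hydride-transfer-like three-centre transition state, forming C4–C5 and releasing the catalyst. The closest known reaction type is the dirhodium-catalysed intramolecular 1,5 C–H insertion of α-alkyl-α-diazo esters into benzylic or ether-activated C–H bonds, which gives cis-2-arylcyclopentanecarboxylates and tetrahydrofuran-3-carboxylates. The oxolane closes as a five-membered ring by 1,5 insertion through a six-centre, chair-like array of C4, C3, C2, O1, C5 and the migrating hydrogen. C5 is set by that chair, in which the C2 aryl and C3 methyl groups (anti, hence both pseudo-equatorial) are fixed and the trimethoxyphenyl group also takes a pseudo-equatorial place, so that it ends cis to the C2 aryl group. C4 is set kinetically in the same transition state with the ester pseudo-equatorial and hence cis to the new C5 aryl group, as in the precedent; this centre is not relied on, since step 9 resets it, and any of the C4 epimer formed alongside is carried on with 13. The step needs site selectivity for 1,5 insertion over 1,2-hydride migration from C3 and over attack on the arene rings, which should be secured by the doubly activated (benzylic and α-oxygen) C–H bond, the inductive deactivation of the C3–H bond by the C2 oxygen, the bulky triphenylacetate ligands and the low temperature.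

**Step 9**
Reactants: 13 methyl (2R,3S,4S,5S)-5-(3,4-dimethoxyphenyl)-4-methyl-2-(3,4,5-trimethoxyphenyl)oxolane-3-carboxylate
Product: 14 methyl (2R,3R,4S,5S)-5-(3,4-dimethoxyphenyl)-4-methyl-2-(3,4,5-trimethoxyphenyl)oxolane-3-carboxylate (ester at C4 of the target numbering; trans to the C5 aryl group; cis to the C3 methyl)
Conditions: NaOMe (0.2 equiv), MeOH, rt → 50 °C; AcOH quench; chromatography, recovered 13 resubmitted
Reagents that add atoms: none
Why: Base-mediated epimerisation of the ester α-carbon through its enolate under thermodynamic control, 14 (ester trans to the C5 aryl group and cis only to the smaller C3 methyl) being expected to be favoured over 13 (ester cis to the aryl group), while β-elimination of O1 from the enolate is stereoelectronically disfavoured in the five-membered ring.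

**Step 10**
Reactants: 14 methyl (2R,3R,4S,5S)-5-(3,4-dimethoxyphenyl)-4-methyl-2-(3,4,5-trimethoxyphenyl)oxolane-3-carboxylate
Product: 15 [(2R,3S,4S,5S)-5-(3,4-dimethoxyphenyl)-4-methyl-2-(3,4,5-trimethoxyphenyl)oxolan-3-yl]methanol
Conditions: LiAlH4, THF, 0 °C; H2O/aq. NaOH work-up
Reagents that add atoms: none
Why: LiAlH4 reduction of the methyl ester to the primary alcohol, which removes the acidity at C4 and so freezes its configuration.

**Step 11**
Reactants: 15 [(2R,3S,4S,5S)-5-(3,4-dimethoxyphenyl)-4-methyl-2-(3,4,5-trimethoxyphenyl)oxolan-3-yl]methanol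
Product: 16 [(2R,3S,4S,5S)-5-(3,4-dimethoxyphenyl)-4-methyl-2-(3,4,5-trimethoxyphenyl)oxolan-3-yl]methyl 4-methylbenzenesulfonate
Conditions: TsCl, Et3N, 4-(dimethylamino)pyridine (cat.), CH2Cl2, 0 °C → rt
Reagents that add atoms: 4-methylbenzenesulfonyl chloride, Cc1ccc(cc1)S(=O)(=O)Cl
Why: O-sulfonylation (tosylate formation) of the primary alcohol under amine base, turning the hydroxyl into a leaving group without touching a ring stereocentre.

**Step 12**
Reactants: 16 [(2R,3S,4S,5S)-5-(3,4-dimethoxyphenyl)-4-methyl-2-(3,4,5-trimethoxyphenyl)oxolan-3-yl]methyl 4-methylbenzenesulfonate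
Product: 17 (2S,3S,4R,5R)-2-(3,4-dimethoxyphenyl)-3,4-dimethyl-5-(3,4,5-trimethoxyphenyl)oxolane (CNP0210192.3)
Conditions: LiEt3BH, THF, 0 °C → rt
Reagents that add atoms: none
Why: SN2 hydride displacement of the primary tosylate by lithium triethylborohydride, converting CH2OTs into the C4 methyl group with no stereocentre involved and with the aryl methyl ethers and the oxolane inert to the reagent.

**Compound list**

1 | 3,4-dimethoxybenzaldehyde | COc1ccc(C=O)cc1OC | starting material
2 | (E)-crotylboronic acid pinacol ester | C/C=C/CB1OC(C)(C)C(C)(C)O1 | starting material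
3 | 2-{[(1S,2S)-1-(3,4-dimethoxyphenyl)-2-methylbut-3-en-1-yl]oxy}-4,4,5,5-tetramethyl-1,3,2-dioxaborolane | COc1ccc([C@@H](OB2OC(C)(C)C(C)(C)O2)[C@@H](C)C=C)cc1OC | intermediate
4 | (1S,2S)-1-(3,4-dimethoxyphenyl)-2-methylbut-3-en-1-ol | COc1ccc([C@@H](O)[C@@H](C)C=C)cc1OC | intermediate
5 | 5-(bromomethyl)-1,2,3-trimethoxybenzene | COc1cc(CBr)cc(OC)c1OC | starting material
6 | 5-({[(1S,2S)-1-(3,4-dimethoxyphenyl)-2-methylbut-3-en-1-yl]oxy}methyl)-1,2,3-trimethoxybenzene | COc1ccc([C@@H](OCc2cc(OC)c(OC)c(OC)c2)[C@@H](C)C=C)cc1OC | intermediate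
7 | 9-{(3S,4S)-4-(3,4-dimethoxyphenyl)-3-methyl-4-[(3,4,5-trimethoxyphenyl)methoxy]butyl}-9-borabicyclo[3.3.1]nonane | COc1ccc([C@@H](OCc2cc(OC)c(OC)c(OC)c2)[C@@H](C)CCB2C3CCCC2CCC3)cc1OC | intermediate
8 | (3S,4S)-4-(3,4-dimethoxyphenyl)-3-methyl-4-[(3,4,5-trimethoxyphenyl)methoxy]butan-1-ol | COc1ccc([C@@H](OCc2cc(OC)c(OC)c(OC)c2)[C@@H](C)CCO)cc1OC | intermediate
9 | (3S,4S)-4-(3,4-dimethoxyphenyl)-3-methyl-4-[(3,4,5-trimethoxyphenyl)methoxy]butanoic acid | COc1ccc([C@@H](OCc2cc(OC)c(OC)c(OC)c2)[C@@H](C)CC(=O)O)cc1OC | intermediate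
10 | methyl (3S,4S)-4-(3,4-dimethoxyphenyl)-3-methyl-4-[(3,4,5-trimethoxyphenyl)methoxy]butanoate | COc1ccc([C@@H](OCc2cc(OC)c(OC)c(OC)c2)[C@@H](C)CC(=O)OC)cc1OC | intermediate
11 | methyl (3S,4S)-2-benzoyl-4-(3,4-dimethoxyphenyl)-3-methyl-4-[(3,4,5-trimethoxyphenyl)methoxy]butanoate (C2 epimers) | COc1ccc([C@@H](OCc2cc(OC)c(OC)c(OC)c2)[C@@H](C)C(C(=O)c2ccccc2)C(=O)OC)cc1OC | intermediate
12 | methyl (3S,4S)-2-diazo-4-(3,4-dimethoxyphenyl)-3-methyl-4-[(3,4,5-trimethoxyphenyl)methoxy]butanoate | COc1ccc([C@@H](OCc2cc(OC)c(OC)c(OC)c2)[C@@H](C)C(=[N+]=[N-])C(=O)OC)cc1OC | intermediate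
13 | methyl (2R,3S,4S,5S)-5-(3,4-dimethoxyphenyl)-4-methyl-2-(3,4,5-trimethoxyphenyl)oxolane-3-carboxylate (ester cis to the adjacent trimethoxyphenyl group) | COc1ccc([C@H]2O[C@@H](c3cc(OC)c(OC)c(OC)c3)[C@@H](C(=O)OC)[C@@H]2C)cc1OC | intermediate
14 | methyl (2R,3R,4S,5S)-5-(3,4-dimethoxyphenyl)-4-methyl-2-(3,4,5-trimethoxyphenyl)oxolane-3-carboxylate (ester trans to the adjacent trimethoxyphenyl group) | COc1ccc([C@H]2O[C@@H](c3cc(OC)c(OC)c(OC)c3)[C@H](C(=O)OC)[C@@H]2C)cc1OC | intermediate
15 | [(2R,3S,4S,5S)-5-(3,4-dimethoxyphenyl)-4-methyl-2-(3,4,5-trimethoxyphenyl)oxolan-3-yl]methanol | COc1ccc([C@H]2O[C@@H](c3cc(OC)c(OC)c(OC)c3)[C@H](CO)[C@@H]2C)cc1OC | intermediate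
16 | [(2R,3S,4S,5S)-5-(3,4-dimethoxyphenyl)-4-methyl-2-(3,4,5-trimethoxyphenyl)oxolan-3-yl]methyl 4-methylbenzenesulfonate | COc1ccc([C@H]2O[C@@H](c3cc(OC)c(OC)c(OC)c3)[C@H](COS(=O)(=O)c3ccc(C)cc3)[C@@H]2C)cc1OC | intermediate
17 | (2S,3S,4R,5R)-2-(3,4-dimethoxyphenyl)-3,4-dimethyl-5-(3,4,5-trimethoxyphenyl)oxolane | COc1ccc([C@H]2O[C@@H](c3cc(OC)c(OC)c(OC)c3)[C@H](C)[C@@H]2C)cc1OC | target

**Step count and risks**

Total step count: 12. Longest linear sequence: 12 steps (1 → 17).

Steps most likely to fail:

**Step 8 (key step).** The carbene may be lost by 1,2-hydride migration from C3 to give the α,β-unsaturated ester, or by electrophilic attack on the electron-rich dimethoxyphenyl ring (five-membered closure onto its ortho carbon). The insertion may also proceed with poor facial control at C5.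

**Step 9.** The equilibrium at C4 may not lie far enough on the side of 14, because the ester has a cis neighbour in either epimer. The enolate may also open the ring by β-elimination of O1 and reclose with loss of the C5 configuration.

**Step 7.** At the hindered, β-branched α-carbon the enolate may attack the sulfonyl azide slowly, and simple debenzoylation back to 10 may compete with diazo transfer. The fallback makes the diazo group by diazotisation of an amine; it sets out from 10 and comes back to the route at 12. Enolate azidation (KN(SiMe3)2, THF, −78 °C; 2,4,6-triisopropylbenzenesulfonyl azide; AcOH quench) should give the α-azido ester F1 (C2 epimers). Staudinger reduction (PPh3, THF/H2O) should give the α-amino ester F2, and diazotisation (isoamyl nitrite, AcOH cat., CHCl3, reflux) should give 12. C3 and C4 of the chain are β and γ to the carbonyl throughout and are not at risk.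

**Further compounds**

F1 | step 7 | methyl (3S,4S)-2-azido-4-(3,4-dimethoxyphenyl)-3-methyl-4-[(3,4,5-trimethoxyphenyl)methoxy]butanoate (C2 epimers) | COc1ccc([C@@H](OCc2cc(OC)c(OC)c(OC)c2)[C@@H](C)C(N=[N+]=[N-])C(=O)OC)cc1OC
F2 | step 7 | methyl (3S,4S)-2-amino-4-(3,4-dimethoxyphenyl)-3-methyl-4-[(3,4,5-trimethoxyphenyl)methoxy]butanoate (C2 epimers) | COc1ccc([C@@H](OCc2cc(OC)c(OC)c(OC)c2)[C@@H](C)C(N)C(=O)OC)cc1OC
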